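**Retrosynthetic overview**

1. The 2-methoxy-4-pyranone is taken back to an ester on C1 (aldehyde, keto ester dianion aldol, oxidation, cyclisation, base-free O-methylation). The C6 enone is taken back to a propynyl carbinol (Meyer–Schuster) made from a C6 acyl group.
2. Feature used: in the carbocycle C1 (quaternary: Me and pyranone) – C2H=C3(Me)–C4H=C5(Me) – C6H (side chain), the diene carbons C2–C5 carry H, Me, H, Me exactly as C3–C6 of 4,6-dimethyl-2H-pyran-2-one do. The cis substituents on C1 and C6 are the two carbonyl carbons of a (Z)-2-methylbutenedioyl unit.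
3. Key disconnection: C1–C2 and C5–C6 by [4+2] addition of the pyrone to a citraconate imide ester, then loss of CO2. The (4R)-benzyl oxazolidinone on the C6 carbonyl activates the alkene and sets both stereocentres.
4. Ring order: carbocycle first (step 3), pyranone last (step 12). The dienophile comes in two steps from citraconic anhydride.

Key step: step 3

Assumption: the Me2AlCl chelate of 5 reacts as the s-cis enoyl conformer with the diene adding anti to the benzyl group, as for other N-enoyl oxazolidinones; on that model the (4R)-auxiliary leads to the (1S,6S) ring of the target, and the carbinol centre made in step 6 is carried as an epimer mixture because step 13 removes it.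

**Route**

Step 1
Reactants: 1 (R)-4-benzyloxazolidin-2-one; 2 citraconic anhydride
Product: 4 (Z)-4-[(4R)-4-benzyl-2-oxo-1,3-oxazolidin-3-yl]-2-methyl-4-oxobut-2-enoic acid, via N-lithio oxazolidinone 3 (not isolated)
Conditions: n-BuLi, THF, −78 °C; then 2, −78 °C; cold 1 M HCl work-up; crude acid used at once
Reagents that add atoms: none
Why: N-acylation of a lithiated oxazolidinone by ring opening of a cyclic anhydride should take place at the C5 carbonyl, which is flanked by the alkene CH and not by the methyl-bearing carbon, and opening a ring leaves the alkene Z; the acid is not stored because a cis acid can close back onto the imide.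

Step 2
Reactants: 4 (Z)-4-[(4R)-4-benzyl-2-oxo-1,3-oxazolidin-3-yl]-2-methyl-4-oxobut-2-enoic acid
Product: 5 methyl (Z)-4-[(4R)-4-benzyl-2-oxo-1,3-oxazolidin-3-yl]-2-methyl-4-oxobut-2-enoate
Conditions: TMSCHN2 (added until the yellow colour just persists), toluene/MeOH 4:1, 0 °C
Reagents that add atoms: trimethylsilyldiazomethane, C[Si](C)(C)C=[N+]=[N-]
Why: Esterification of a carboxylic acid with trimethylsilyldiazomethane is fast at 0 °C without base or heat, so the Z alkene and the imide should survive, and the short contact time avoids dipolar cycloaddition to the electron-poor alkene.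

Step 3
Reactants: 5 methyl (Z)-4-[(4R)-4-benzyl-2-oxo-1,3-oxazolidin-3-yl]-2-methyl-4-oxobut-2-enoate; 6 4,6-dimethyl-2H-pyran-2-one
Product: 8 methyl (1S,6R)-6-{[(4R)-4-benzyl-2-oxo-1,3-oxazolidin-3-yl]carbonyl}-1,3,5-trimethylcyclohexa-2,4-diene-1-carboxylate, via bridged lactone 7 (not isolated)
Conditions: Me2AlCl (1.5 equiv), CH2Cl2, −78 °C; then 6 (3 equiv), −40 → 0 °C; aqueous KNaC4H4O6 work-up; crude 7 in toluene, 110 °C
Reagents that add atoms: none
Why: Me2AlCl binds both imide carbonyls of 5 as a chelate with the enoyl unit s-cis, and the diene C3=C4–C5=C6 of 6 adds in a concerted, asynchronous normal-demand [4+2] to give the 2-oxabicyclo[2.2.2]oct-7-en-3-ones 7, which lose CO2 by retro-[4+2] at 110 °C; the closest known reactions are the Lewis-acid-promoted Diels–Alder addition of N-enoyl oxazolidinones and the 2-pyrone cycloaddition/decarboxylation route to cyclohexa-1,3-dienes. The carbocycle is closed by intermolecular cycloaddition, both ring bonds (C1–C2 and C5–C6) forming on one face of the alkene, and the cycloreversion only removes the lactone bridge. Suprafacial addition turns the Z geometry of 5 into the cis relation of the C1 ester and the C6 acyl group, and the endo or exo position of the bridge is erased with the CO2, so both adducts give the same diene. The absolute configuration at C1 and C6 is set by the (4R)-benzyl group, which shields one face of the chelated s-cis dienophile so that the pyrone adds anti to it, and this corresponds to (1S,6R)-8. The regiochemistry needed (pyrone C3 to the methyl- and ester-bearing carbon) follows because C3 is the nucleophilic terminus and attacks the β-carbon of the activated imide, and because this avoids joining that fully substituted carbon to the methyl-bearing pyrone C6. Low temperature keeps the Z alkene intact before it reacts, the quaternary C1 blocks aromatisation after CO2 loss, and removing the Lewis acid before heating, with 6 in excess, keeps 8 from adding a second dienophile.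

Step 4
Reactants: 8 methyl (1S,6R)-6-{[(4R)-4-benzyl-2-oxo-1,3-oxazolidin-3-yl]carbonyl}-1,3,5-trimethylcyclohexa-2,4-diene-1-carboxylate
Product: 9 methyl (1S,6R)-6-[(ethylsulfanyl)carbonyl]-1,3,5-trimethylcyclohexa-2,4-diene-1-carboxylate
Conditions: EtSH, n-BuLi, THF, 0 °C; aqueous NH4Cl
Reagents that add atoms: ethanethiol (used as LiSEt), CCS
Why: Thiolate cleavage of an N-acyl oxazolidinone (transthioesterification) attacks the exocyclic carbonyl even when it is hindered, the thiolate is too weak a base to epimerise C6 and does not touch the quaternary ester, and the auxiliary is recovered.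

Step 5
Reactants: 9 methyl (1S,6R)-6-[(ethylsulfanyl)carbonyl]-1,3,5-trimethylcyclohexa-2,4-diene-1-carboxylate
Product: 10 methyl (1S,6R)-6-acetyl-1,3,5-trimethylcyclohexa-2,4-diene-1-carboxylate
Conditions: Me2CuLi (from MeLi and CuI), Et2O, −78 → −40 °C; aqueous NH4Cl
Reagents that add atoms: methyllithium (used as Me2CuLi), [Li]C
Why: Ketone synthesis from a thioester and a lithium dialkylcuprate stops at the ketone and leaves the methyl ester alone, and the weakly basic reagent at low temperature should not epimerise C6.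

Step 6
Reactants: 10 methyl (1S,6R)-6-acetyl-1,3,5-trimethylcyclohexa-2,4-diene-1-carboxylate
Product: 11 methyl (1S,6R)-6-(2-hydroxypent-3-yn-2-yl)-1,3,5-trimethylcyclohexa-2,4-diene-1-carboxylate (both carbinol epimers)
Conditions: MeC≡CMgBr, THF, −20 → 0 °C; AcOH quench at −20 °C
Reagents that add atoms: 1-propynylmagnesium bromide, CC#C[Mg]Br
Why: 1,2-Addition of an alkynyl Grignard reagent to a methyl ketone should win over enolisation because the nucleophile is weakly basic, the hindered ester is not attacked, the cold quench limits lactonisation onto the cis ester, and the new carbinol centre is destroyed in step 13.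

Step 7
Reactants: 11 methyl (1S,6R)-6-(2-hydroxypent-3-yn-2-yl)-1,3,5-trimethylcyclohexa-2,4-diene-1-carboxylate
Product: 12 methyl (1S,6R)-1,3,5-trimethyl-6-[2-(triethylsilyloxy)pent-3-yn-2-yl]cyclohexa-2,4-diene-1-carboxylate
Conditions: TESOTf, 2,6-lutidine, CH2Cl2, −78 → 0 °C
Reagents that add atoms: triethylsilyl trifluoromethanesulfonate, CC[Si](CC)(CC)OS(=O)(=O)C(F)(F)F
Why: Silylation of a tertiary alcohol with a silyl triflate and a hindered pyridine base is general, and the TES ether prevents lactone or lactol formation with the cis C1 carbonyl group and tolerates hydride, strong base and DBU.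

Step 8
Reactants: 12 methyl (1S,6R)-1,3,5-trimethyl-6-[2-(triethylsilyloxy)pent-3-yn-2-yl]cyclohexa-2,4-diene-1-carboxylate
Product: 13 {(1S,6R)-1,3,5-trimethyl-6-[2-(triethylsilyloxy)pent-3-yn-2-yl]cyclohexa-2,4-dien-1-yl}methanol
Conditions: i-Bu2AlH (3 equiv), CH2Cl2, −78 → 0 °C; aqueous KNaC4H4O6
Reagents that add atoms: none
Why: Reduction of an ester to the primary alcohol with i-Bu2AlH works on neopentyl esters, and the silyl ether, the internal alkyne and the unactivated diene are inert at or below 0 °C.

Step 9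
Reactants: 13 {(1S,6R)-1,3,5-trimethyl-6-[2-(triethylsilyloxy)pent-3-yn-2-yl]cyclohexa-2,4-dien-1-yl}methanol
Product: 14 (1S,6R)-1,3,5-trimethyl-6-[2-(triethylsilyloxy)pent-3-yn-2-yl]cyclohexa-2,4-diene-1-carbaldehyde
Conditions: Dess–Martin periodinane, pyridine, CH2Cl2, 0 °C → rt
Reagents that add atoms: none
Why: Dess–Martin oxidation of a primary alcohol is mild and buffered, and the aldehyde has no α-hydrogen, so it can neither enolise nor epimerise.

Step 10
Reactants: 14 (1S,6R)-1,3,5-trimethyl-6-[2-(triethylsilyloxy)pent-3-yn-2-yl]cyclohexa-2,4-diene-1-carbaldehyde; 15 methyl 2-methyl-3-oxopentanoate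
Product: 17 methyl 5-hydroxy-2,4-dimethyl-3-oxo-5-{(1S,6R)-1,3,5-trimethyl-6-[2-(triethylsilyloxy)pent-3-yn-2-yl]cyclohexa-2,4-dien-1-yl}pentanoate (mixture of diastereomers), via keto ester dianion 16 (not isolated)
Conditions: 15 (3 equiv), LiN(i-Pr)2 (6 equiv), THF, 0 °C; then 14, −78 °C; AcOH quench
Reagents that add atoms: none
Why: Aldol addition of a β-keto ester dianion through its γ-carbon to a non-enolisable aldehyde is the standard entry to polypropionate pyranones, and the three new stereocentres, formed as a mixture, are all removed in steps 11 and 12.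

Step 11
Reactants: 17 methyl 5-hydroxy-2,4-dimethyl-3-oxo-5-{(1S,6R)-1,3,5-trimethyl-6-[2-(triethylsilyloxy)pent-3-yn-2-yl]cyclohexa-2,4-dien-1-yl}pentanoate
Product: 18 methyl 2,4-dimethyl-3,5-dioxo-5-{(1S,6R)-1,3,5-trimethyl-6-[2-(triethylsilyloxy)pent-3-yn-2-yl]cyclohexa-2,4-dien-1-yl}pentanoate (keto/enol and epimer mixture)
Conditions: Dess–Martin periodinane, pyridine, CH2Cl2, rt
Reagents that add atoms: none
Why: Dess–Martin oxidation converts the δ-hydroxy β-keto ester into the β,δ-diketo ester under non-basic conditions, so no retro-aldol cleavage is expected.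

Step 12
Reactants: 18 methyl 2,4-dimethyl-3,5-dioxo-5-{(1S,6R)-1,3,5-trimethyl-6-[2-(triethylsilyloxy)pent-3-yn-2-yl]cyclohexa-2,4-dien-1-yl}pentanoate
Product: 19 4-hydroxy-3,5-dimethyl-6-{(1S,6R)-1,3,5-trimethyl-6-[2-(triethylsilyloxy)pent-3-yn-2-yl]cyclohexa-2,4-dien-1-yl}-2H-pyran-2-one
Conditions: DBU, toluene, rt → 50 °C; aqueous citric acid wash
Reagents that add atoms: none
Why: Base-mediated cyclisation of a β,δ-diketo ester (the δ-enol oxygen attacks the ester, methanol is lost) closes the pyranone ring and is driven by formation of the aromatic 4-hydroxy-2-pyranone.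

Step 13
Reactants: 19 4-hydroxy-3,5-dimethyl-6-{(1S,6R)-1,3,5-trimethyl-6-[2-(triethylsilyloxy)pent-3-yn-2-yl]cyclohexa-2,4-dien-1-yl}-2H-pyran-2-one
Product: 21 4-hydroxy-3,5-dimethyl-6-{(1S,6S)-1,3,5-trimethyl-6-[(2E)-4-oxopent-2-en-2-yl]cyclohexa-2,4-dien-1-yl}-2H-pyran-2-one, via free propargylic alcohol 20 (not isolated)
Conditions: Bu4NReO4 (10 mol %), TsOH·H2O (20 mol %), CH2Cl2 containing H2O (2 equiv), rt
Reagents that add atoms: none
Why: The acid removes the TES group and the perrhenate then catalyses the Meyer–Schuster rearrangement (1,3-shift of oxygen through the propargyl perrhenate ester to the allenol, then tautomerisation) without a free carbocation, and the E enone, with the ring trans to the acetyl group, is the thermodynamic isomer under the acidic conditions.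

Step 14
Reactants: 21 4-hydroxy-3,5-dimethyl-6-{(1S,6S)-1,3,5-trimethyl-6-[(2E)-4-oxopent-2-en-2-yl]cyclohexa-2,4-dien-1-yl}-2H-pyran-2-one
Product: 22 2-methoxy-3,5-dimethyl-6-{(1S,6S)-1,3,5-trimethyl-6-[(2E)-4-oxopent-2-en-2-yl]cyclohexa-2,4-dien-1-yl}-4H-pyran-4-one
Conditions: MeOTf (3 equiv), CH2Cl2, rt; then aqueous NaHCO3
Reagents that add atoms: methyl trifluoromethanesulfonate, COS(=O)(=O)C(F)(F)F
Why: Base-free O-methylation with a hard methylating agent takes place at the C2 carbonyl oxygen of the hydroxypyranone to give a 4-hydroxy-2-methoxypyrylium salt, which cannot be methylated again and gives the 2-methoxy-4-pyranone on basic work-up, while the enone and the diene are not nucleophilic enough to react.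

**Compound list**

1 | (R)-4-benzyloxazolidin-2-one | O=C1OC[C@@H](Cc2ccccc2)N1 | starting material
2 | citraconic anhydride (3-methylfuran-2,5-dione) | CC1=CC(=O)OC1=O | starting material
3 | N-lithio-(R)-4-benzyloxazolidin-2-one | [Li+].O=C1OC[C@@H](Cc2ccccc2)[N-]1 | intermediate
4 | (Z)-4-[(4R)-4-benzyl-2-oxo-1,3-oxazolidin-3-yl]-2-methyl-4-oxobut-2-enoic acid | OC(=O)/C(C)=C\C(=O)N1[C@H](Cc2ccccc2)COC1=O | intermediate
5 | methyl (Z)-4-[(4R)-4-benzyl-2-oxo-1,3-oxazolidin-3-yl]-2-methyl-4-oxobut-2-enoate | COC(=O)/C(C)=C\C(=O)N1[C@H](Cc2ccccc2)COC1=O | intermediate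
6 | 4,6-dimethyl-2H-pyran-2-one | Cc1cc(C)oc(=O)c1 | starting material
7 | methyl 6-{[(4R)-4-benzyl-2-oxo-1,3-oxazolidin-3-yl]carbonyl}-1,5,8-trimethyl-3-oxo-2-oxabicyclo[2.2.2]oct-7-ene-5-carboxylate (ester and imide cis; endo and exo lactone bridge) | COC(=O)[C@@]1(C)C2C(C)=CC(C)(OC2=O)[C@H]1C(=O)N3[C@H](Cc4ccccc4)COC3=O | intermediate
8 | methyl (1S,6R)-6-{[(4R)-4-benzyl-2-oxo-1,3-oxazolidin-3-yl]carbonyl}-1,3,5-trimethylcyclohexa-2,4-diene-1-carboxylate | COC(=O)[C@@]1(C)C=C(C)C=C(C)[C@H]1C(=O)N2[C@H](Cc3ccccc3)COC2=O | intermediate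
9 | methyl (1S,6R)-6-[(ethylsulfanyl)carbonyl]-1,3,5-trimethylcyclohexa-2,4-diene-1-carboxylate | COC(=O)[C@@]1(C)C=C(C)C=C(C)[C@H]1C(=O)SCC | intermediate
10 | methyl (1S,6R)-6-acetyl-1,3,5-trimethylcyclohexa-2,4-diene-1-carboxylate | COC(=O)[C@@]1(C)C=C(C)C=C(C)[C@H]1C(C)=O | intermediate
11 | methyl (1S,6R)-6-(2-hydroxypent-3-yn-2-yl)-1,3,5-trimethylcyclohexa-2,4-diene-1-carboxylate (carbinol epimers) | COC(=O)[C@@]1(C)C=C(C)C=C(C)[C@H]1C(C)(O)C#CC | intermediate
12 | methyl (1S,6R)-1,3,5-trimethyl-6-[2-(triethylsilyloxy)pent-3-yn-2-yl]cyclohexa-2,4-diene-1-carboxylate | COC(=O)[C@@]1(C)C=C(C)C=C(C)[C@H]1C(C)(O[Si](CC)(CC)CC)C#CC | intermediate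
13 | {(1S,6R)-1,3,5-trimethyl-6-[2-(triethylsilyloxy)pent-3-yn-2-yl]cyclohexa-2,4-dien-1-yl}methanol | OC[C@@]1(C)C=C(C)C=C(C)[C@H]1C(C)(O[Si](CC)(CC)CC)C#CC | intermediate
14 | (1S,6R)-1,3,5-trimethyl-6-[2-(triethylsilyloxy)pent-3-yn-2-yl]cyclohexa-2,4-diene-1-carbaldehyde | O=C[C@@]1(C)C=C(C)C=C(C)[C@H]1C(C)(O[Si](CC)(CC)CC)C#CC | intermediate
15 | methyl 2-methyl-3-oxopentanoate | CCC(=O)C(C)C(=O)OC | starting material
16 | dilithium dianion of methyl 2-methyl-3-oxopentanoate | [Li+].[Li+].C[CH-]C(=O)[C-](C)C(=O)OC | intermediate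
17 | methyl 5-hydroxy-2,4-dimethyl-3-oxo-5-{(1S,6R)-1,3,5-trimethyl-6-[2-(triethylsilyloxy)pent-3-yn-2-yl]cyclohexa-2,4-dien-1-yl}pentanoate (diastereomer mixture) | COC(=O)C(C)C(=O)C(C)C(O)[C@@]1(C)C=C(C)C=C(C)[C@H]1C(C)(O[Si](CC)(CC)CC)C#CC | intermediate
18 | methyl 2,4-dimethyl-3,5-dioxo-5-{(1S,6R)-1,3,5-trimethyl-6-[2-(triethylsilyloxy)pent-3-yn-2-yl]cyclohexa-2,4-dien-1-yl}pentanoate | COC(=O)C(C)C(=O)C(C)C(=O)[C@@]1(C)C=C(C)C=C(C)[C@H]1C(C)(O[Si](CC)(CC)CC)C#CC | intermediate
19 | 4-hydroxy-3,5-dimethyl-6-{(1S,6R)-1,3,5-trimethyl-6-[2-(triethylsilyloxy)pent-3-yn-2-yl]cyclohexa-2,4-dien-1-yl}-2H-pyran-2-one | O=c1oc([C@@]2(C)C=C(C)C=C(C)[C@H]2C(C)(O[Si](CC)(CC)CC)C#CC)c(C)c(O)c1C | intermediate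
20 | 4-hydroxy-6-[(1S,6R)-6-(2-hydroxypent-3-yn-2-yl)-1,3,5-trimethylcyclohexa-2,4-dien-1-yl]-3,5-dimethyl-2H-pyran-2-one | O=c1oc([C@@]2(C)C=C(C)C=C(C)[C@H]2C(C)(O)C#CC)c(C)c(O)c1C | intermediate
21 | 4-hydroxy-3,5-dimethyl-6-{(1S,6S)-1,3,5-trimethyl-6-[(2E)-4-oxopent-2-en-2-yl]cyclohexa-2,4-dien-1-yl}-2H-pyran-2-one | O=c1oc([C@@]2(C)C=C(C)C=C(C)[C@H]2/C(C)=C/C(C)=O)c(C)c(O)c1C | intermediate
22 | 2-methoxy-3,5-dimethyl-6-{(1S,6S)-1,3,5-trimethyl-6-[(2E)-4-oxopent-2-en-2-yl]cyclohexa-2,4-dien-1-yl}-4H-pyran-4-one | COc1oc([C@@]2(C)C=C(C)C=C(C)[C@H]2/C(C)=C/C(C)=O)c(C)c(=O)c1C | target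

**Step count and risks**

Total steps: 14. Longest linear sequence: 14 steps (1 → 22; 2, 6 and 15 enter as purchased materials).

Steps most likely to fail:

1. Step 3. The pyrone carbonyl may compete for Me2AlCl so that the dienophile stays unactivated. The Z-enoyl unit may twist out of the chelate plane, which would erode facial discrimination by the benzyl group. A stepwise Michael-type attack of pyrone C3 would allow bond rotation and loss of the cis relation. Fallback, setting out from 2 and 6 and returning at 8: the cycloaddition is run thermally with the anhydride itself as dienophile, and the auxiliary is attached afterwards as a resolving handle. Heating 2 with excess 6 in toluene at 110 °C should give the racemic bridged anhydride lactone F1, steric demand again directing the methyl-bearing alkene carbon to pyrone C3. At 140 °C this loses CO2 to give the racemic cis-fused diene anhydride F2. N-Lithio oxazolidinone 3 should open F2 at the carbonyl on the CH carbon, giving the diastereomeric imide acids F3. TMSCHN2 then gives 8 together with its (1R,6S) ring diastereomer F4, and the two are separated by chromatography or crystallisation.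

2. Step 13. The tertiary propargylic alcohol may ionise under acid and eliminate towards C6–H, the ring diene may migrate, or the E/Z equilibration of the enone may stay incomplete. Fallback, setting out from 19 and returning at 21: Bu4NF/AcOH in THF frees the alcohol 20, which is isolated. Semihydrogenation (H2, Pd on CaCO3 poisoned with Pb(OAc)2, quinoline) gives the Z allylic tertiary alcohol F5. Oxidative 1,3-transposition with pyridinium chlorochromate in CH2Cl2 (Babler–Dauben) then gives 21 through a chromate ester shift in place of alkyne activation.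

3. Step 1. The nitrogen nucleophile may attack the methyl-flanked carbonyl in part, the free cis acid may close back onto the imide with loss of the auxiliary, and the alkene may isomerise from Z to E. Fallback, setting out from 2 and returning at 5: the regiochemistry is fixed at the stage of stable, separable half esters and the auxiliary is attached last. tert-Butanol with DMAP opens 2 at the unhindered carbonyl to tert-butyl hydrogen citraconate F6. TMSCHN2 gives the mixed tert-butyl methyl diester F7. CF3CO2H in CH2Cl2 removes the tert-butyl group to give the monomethyl ester acid F8. Pivaloyl chloride/Et3N converts F8 into the mixed pivalic anhydride F9, which acylates 1 in the presence of LiCl to give 5.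

**Further compounds**

F1 | step 3 | racemic [4+2] adduct of 6 and 2: 1,5,8-trimethyl-3-oxo-2-oxabicyclo[2.2.2]oct-7-ene-5,6-dicarboxylic anhydride (endo and exo) | CC12OC(=O)C(C(C)=C1)C1(C)C(=O)OC(=O)C21
F2 | step 3 | rac-cis-3a,5,7-trimethyl-3a,7a-dihydro-2-benzofuran-1,3-dione (one enantiomer drawn) | C[C@]12C=C(C)C=C(C)[C@H]1C(=O)OC2=O
F3 | step 3 | cis-6-{[(4R)-4-benzyl-2-oxo-1,3-oxazolidin-3-yl]carbonyl}-1,3,5-trimethylcyclohexa-2,4-diene-1-carboxylic acid (both ring configurations) | OC(=O)C1(C)C=C(C)C=C(C)C1C(=O)N2[C@H](Cc3ccccc3)COC2=O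
F4 | step 3 | methyl (1R,6S)-6-{[(4R)-4-benzyl-2-oxo-1,3-oxazolidin-3-yl]carbonyl}-1,3,5-trimethylcyclohexa-2,4-diene-1-carboxylate | COC(=O)[C@]1(C)C=C(C)C=C(C)[C@@H]1C(=O)N2[C@H](Cc3ccccc3)COC2=O
F5 | step 13 | 4-hydroxy-6-{(1S,6R)-6-[(3Z)-2-hydroxypent-3-en-2-yl]-1,3,5-trimethylcyclohexa-2,4-dien-1-yl}-3,5-dimethyl-2H-pyran-2-one | O=c1oc([C@@]2(C)C=C(C)C=C(C)[C@H]2C(C)(O)/C=C\C)c(C)c(O)c1C
F6 | step 1 | (Z)-4-tert-butoxy-2-methyl-4-oxobut-2-enoic acid | OC(=O)/C(C)=C\C(=O)OC(C)(C)C
F7 | step 1 | 4-tert-butyl 1-methyl (Z)-2-methylbut-2-enedioate | COC(=O)/C(C)=C\C(=O)OC(C)(C)C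
F8 | step 1 | (Z)-4-methoxy-3-methyl-4-oxobut-2-enoic acid | COC(=O)/C(C)=C\C(=O)O
F9 | step 1 | (Z)-4-methoxy-3-methyl-4-oxobut-2-enoic pivalic anhydride | COC(=O)/C(C)=C\C(=O)OC(=O)C(C)(C)C
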